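Ring C is cut across C4–C4a and C2–C3. This exposes a carbenium ion at C2, stabilised by O1 and the para-oxygenated ring B, whose O1=C2 bond and the C8a=C4a bond of the electron-rich phloroglucinol ring A form a 2-oxonia-diene, and a two-carbon piece C3–C4 carrying O3. The key step is an oxidative oxa-Povarov annulation: DDQ turns a simple benzyl aryl ether into that cation, the chiral (E)-enamine of benzyloxyacetaldehyde adds through C3 to C2, and the iminium carbon C4 is captured by the ring A carbon ortho to O1. Both C–C bonds and both stereocentres arise at once; the pyrrolidine left on C4 is a traceless auxiliary, removed reductively.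

Key step: step 4

Remark: flavan numbering (O1, C2, C3, C4, C4a, C8a; rings A, B, C; primed locants on ring B) is used for all intermediates. A catechol monoester can shift its acyl group to the neighbouring oxygen under base, so no basic operation follows the release of O4'. If the enamine should react through the opposite face, the (R)-enantiomer of amine 8 is taken instead.

Step 1
Reactants: 1 4-(benzyloxy)-3-hydroxybenzaldehyde; 2 3,4,5-tris(benzyloxy)benzoic acid
Product: 3 2-(benzyloxy)-5-formylphenyl 3,4,5-tris(benzyloxy)benzoate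
Conditions: N,N'-diisopropylcarbodiimide, DMAP (cat.), CH2Cl2, 0 °C → rt
Reagents that add atoms: none
Why: Steglich esterification of the only free phenol, which places the protected galloyl group on the future O3' while the future O4' stays benzylated.

Step 2
Reactants: 3 2-(benzyloxy)-5-formylphenyl 3,4,5-tris(benzyloxy)benzoate
Product: 4 2-(benzyloxy)-5-(hydroxymethyl)phenyl 3,4,5-tris(benzyloxy)benzoate
Conditions: NaBH4, THF/MeOH (10:1), −10 °C, short reaction time; aq. NH4Cl
Reagents that add atoms: none
Why: Chemoselective borohydride reduction; the aldehyde is reduced far faster than the electron-rich aryl benzoate is attacked.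

Step 3
Reactants: 4 2-(benzyloxy)-5-(hydroxymethyl)phenyl 3,4,5-tris(benzyloxy)benzoate; 5 3,5-bis(benzyloxy)phenol
Product: 6 2-(benzyloxy)-5-{[3,5-bis(benzyloxy)phenoxy]methyl}phenyl 3,4,5-tris(benzyloxy)benzoate
Conditions: PPh3, diisopropyl azodicarboxylate, THF, 0 °C → rt
Reagents that add atoms: none
Why: Mitsunobu etherification; the primary benzylic alcohol is activated as its oxyphosphonium ion and displaced by the phenoxide of 5 at oxygen, which forms the O1–C2 bond.

Step 4
Reactants: 6 2-(benzyloxy)-5-{[3,5-bis(benzyloxy)phenoxy]methyl}phenyl 3,4,5-tris(benzyloxy)benzoate; 7 (benzyloxy)acetaldehyde; 8 (S)-2-[methoxy(diphenyl)methyl]pyrrolidine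
Product: 12 2-(benzyloxy)-5-[(2R,3S,4R)-3,5,7-tris(benzyloxy)-4-{(2S)-2-[methoxy(diphenyl)methyl]pyrrolidin-1-yl}chroman-2-yl]phenyl 3,4,5-tris(benzyloxy)benzoate, via enamine 9 (not isolated), via oxocarbenium ion pair 10 (not isolated), via iminium ion pair 11 (not isolated)
Conditions: (a) 7 + 8 (1.5 equiv each), 4 Å molecular sieves, CH2Cl2, rt; (b) 6 added slowly to DDQ (2,3-dichloro-5,6-dicyano-1,4-benzoquinone, 1.05 equiv), 4 Å molecular sieves, CH2Cl2, 0 °C; (c) solution of 9 added at −78 °C, then → −20 °C; aq. NaHCO3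
Reagents that add atoms: none
Why: Proposed new method: DDQ removes hydride from the central CH2 of 6, the only benzylic position flanked by an aryloxy group and a para-alkoxyphenyl ring, to give cation 10; the O-bearing carbon of enamine 9 (future C3) adds to C2 and the iminium carbon of 11 (future C4) is then attacked by the ring A carbon ortho to O1, a stepwise formal [4+2]. The closest known reaction types are the Povarov reaction of N-aryl iminium ions with enamines and enol ethers, its oxygen analogue with aryl oxocarbenium ions and alkenes, and the DDQ-mediated oxidative coupling of benzylic ethers with aldehydes through enamines. Ring C closes by a 6-exo-trig attack on the iminium carbon (6-endo with respect to the arene π bond), an intramolecular Mannich-type Friedel–Crafts alkylation that re-aromatises by proton loss to the hydroquinone anion. C3 is controlled by the auxiliary: in the s-trans (E)-enamine the methoxy(diphenyl)methyl group of the (S)-pyrrolidine covers one face, so C2 bonds to the other (Re) face of the OBn-bearing carbon, which corresponds to 3S. C2 and C4 follow from the endo-type arrangement usual for Povarov closures together with the E geometry of 9, which places aryl at C2, OBn at C3 and nitrogen at C4 all equatorial (2,3-trans, 3,4-trans; 2R,4R). The step needs site-selective C–H oxidation, secured by the para-benzyloxy group of ring B and by consuming DDQ before 9 is added, and ring closure ortho to O1, secured because the two ortho positions of ring A are equivalent and each is activated by O1 and both benzyloxy groups.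

Step 5
Reactants: 12 2-(benzyloxy)-5-[(2R,3S,4R)-3,5,7-tris(benzyloxy)-4-{(2S)-2-[methoxy(diphenyl)methyl]pyrrolidin-1-yl}chroman-2-yl]phenyl 3,4,5-tris(benzyloxy)benzoate
Product: 13 2-(benzyloxy)-5-[(2R,3S)-3,5,7-tris(benzyloxy)chroman-2-yl]phenyl 3,4,5-tris(benzyloxy)benzoate
Conditions: Et3SiH (10 equiv), CF3CO2H (10 equiv), CH2Cl2, −20 → 0 °C
Reagents that add atoms: none
Why: Ionic hydrogenation: the protonated pyrrolidine leaves from C4 because the benzylic cation is stabilised by O1 and the 5- and 7-benzyloxy groups (as in acid cleavage of 2,4,6-trialkoxybenzylamines), triethylsilane transfers hydride, C2 and C3 are not involved, and the far less stabilised C2–O1 bond should survive cold, dilute acid.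

Step 6
Reactants: 13 2-(benzyloxy)-5-[(2R,3S)-3,5,7-tris(benzyloxy)chroman-2-yl]phenyl 3,4,5-tris(benzyloxy)benzoate
Product: 14 2-hydroxy-5-[(2R,3S)-3,5,7-trihydroxychroman-2-yl]phenyl 3,4,5-trihydroxybenzoate
Conditions: H2 (1 atm), Pd(OH)2/C, THF/EtOAc, rt, neutral; filtration, concentration below 30 °C
Reagents that add atoms: none
Why: Hydrogenolysis of the seven benzyl ethers in a neutral, non-nucleophilic medium should leave the aryl gallate and the C2–O1 bond intact and avoids the base that would move the galloyl group from O3' to the freed O4'.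

Compound list
1 | 4-(benzyloxy)-3-hydroxybenzaldehyde | O=Cc1ccc(OCc2ccccc2)c(O)c1 | starting material
2 | 3,4,5-tris(benzyloxy)benzoic acid | OC(=O)c1cc(OCc2ccccc2)c(OCc2ccccc2)c(OCc2ccccc2)c1 | starting material
3 | 2-(benzyloxy)-5-formylphenyl 3,4,5-tris(benzyloxy)benzoate | O=Cc1ccc(OCc2ccccc2)c(OC(=O)c2cc(OCc3ccccc3)c(OCc3ccccc3)c(OCc3ccccc3)c2)c1 | intermediate
4 | 2-(benzyloxy)-5-(hydroxymethyl)phenyl 3,4,5-tris(benzyloxy)benzoate | OCc1ccc(OCc2ccccc2)c(OC(=O)c2cc(OCc3ccccc3)c(OCc3ccccc3)c(OCc3ccccc3)c2)c1 | intermediate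
5 | 3,5-bis(benzyloxy)phenol | Oc1cc(OCc2ccccc2)cc(OCc2ccccc2)c1 | starting material
6 | 2-(benzyloxy)-5-{[3,5-bis(benzyloxy)phenoxy]methyl}phenyl 3,4,5-tris(benzyloxy)benzoate | O=C(Oc1cc(COc2cc(OCc3ccccc3)cc(OCc3ccccc3)c2)ccc1OCc1ccccc1)c1cc(OCc2ccccc2)c(OCc2ccccc2)c(OCc2ccccc2)c1 | intermediate
7 | (benzyloxy)acetaldehyde | O=CCOCc1ccccc1 | starting material
8 | (S)-2-[methoxy(diphenyl)methyl]pyrrolidine | COC(c1ccccc1)(c1ccccc1)[C@@H]1CCCN1 | starting material
9 | (S)-1-[(E)-2-(benzyloxy)ethenyl]-2-[methoxy(diphenyl)methyl]pyrrolidine (enamine) | c1ccccc1CO/C=C/N1CCC[C@H]1C(OC)(c1ccccc1)c1ccccc1 | intermediate (not isolated)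
10 | (E)-[3,5-bis(benzyloxy)phenyl]{4-(benzyloxy)-3-[3,4,5-tris(benzyloxy)benzoyloxy]benzylidene}oxonium, ion pair with 2,3-dichloro-5,6-dicyano-4-hydroxyphenolate | O=C(Oc1cc(/C=[O+]/c2cc(OCc3ccccc3)cc(OCc3ccccc3)c2)ccc1OCc1ccccc1)c1cc(OCc2ccccc2)c(OCc2ccccc2)c(OCc2ccccc2)c1.[O-]c1c(Cl)c(Cl)c(O)c(C#N)c1C#N | intermediate (not isolated)
11 | open-chain iminium ion (2R,3S in flavan numbering): (2S)-2-[methoxy(diphenyl)methyl]pyrrolidinium N-ylidene derivative of the 2-(benzyloxy)-3-[3,5-bis(benzyloxy)phenoxy]-3-arylpropanal, same counter-ion as 10 | O=C(Oc1cc([C@@H](Oc2cc(OCc3ccccc3)cc(OCc3ccccc3)c2)[C@@H](OCc2ccccc2)C=[N+]2CCC[C@H]2C(OC)(c2ccccc2)c2ccccc2)ccc1OCc1ccccc1)c1cc(OCc2ccccc2)c(OCc2ccccc2)c(OCc2ccccc2)c1.[O-]c1c(Cl)c(Cl)c(O)c(C#N)c1C#N | intermediate (not isolated)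
12 | 2-(benzyloxy)-5-[(2R,3S,4R)-3,5,7-tris(benzyloxy)-4-{(2S)-2-[methoxy(diphenyl)methyl]pyrrolidin-1-yl}chroman-2-yl]phenyl 3,4,5-tris(benzyloxy)benzoate | O=C(Oc1cc([C@H]2Oc3cc(OCc4ccccc4)cc(OCc4ccccc4)c3[C@@H](N4CCC[C@H]4C(OC)(c4ccccc4)c4ccccc4)[C@@H]2OCc2ccccc2)ccc1OCc1ccccc1)c1cc(OCc2ccccc2)c(OCc2ccccc2)c(OCc2ccccc2)c1 | intermediate
13 | 2-(benzyloxy)-5-[(2R,3S)-3,5,7-tris(benzyloxy)chroman-2-yl]phenyl 3,4,5-tris(benzyloxy)benzoate | O=C(Oc1cc([C@H]2Oc3cc(OCc4ccccc4)cc(OCc4ccccc4)c3C[C@@H]2OCc2ccccc2)ccc1OCc1ccccc1)c1cc(OCc2ccccc2)c(OCc2ccccc2)c(OCc2ccccc2)c1 | intermediate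
14 | 2-hydroxy-5-[(2R,3S)-3,5,7-trihydroxychroman-2-yl]phenyl 3,4,5-trihydroxybenzoate | O=C(Oc1cc([C@H]2Oc3cc(O)cc(O)c3C[C@@H]2O)ccc1O)c1cc(O)c(O)c(O)c1 | target

Total step count: 6
Longest linear sequence: 6 steps (1 → 3 → 4 → 6 → 12 → 13 → 14); compounds 2, 5, 7 and 8 are purchased.

Steps most likely to fail

Step 4 (Proposed new method). The iminium carbon may not be captured by ring A fast enough, so that the ring A phenoxide is lost by beta-elimination from the enamine tautomer. The enamine may also add with poor facial or simple diastereoselectivity. The fallback uses known chemistry, sets out from 6 and comes back at 13. Ether 6 is oxidised with DDQ as before, but the cation is intercepted under catalytic oxidative enamine coupling conditions (7 in excess, 8 in catalytic amount as its benzoate salt, a little water, CH2Cl2, −20 °C). The iminium ion is then hydrolysed and only the C2–C3 bond is formed, which should give 2-(benzyloxy)-5-{(1R,2R)-2-(benzyloxy)-1-[3,5-bis(benzyloxy)phenoxy]-3-oxopropyl}phenyl 3,4,5-tris(benzyloxy)benzoate F1. The crude aldehyde is closed in a separate Lewis-acid step (BF3·OEt2, CH2Cl2, −78 °C), an intramolecular Friedel–Crafts hydroxyalkylation that forms C4–C4a and should give 2-(benzyloxy)-5-[(2R,3S)-3,5,7-tris(benzyloxy)-4-hydroxychroman-2-yl]phenyl 3,4,5-tris(benzyloxy)benzoate F2 as both C4 epimers. Triethylsilane added to the same flask removes the C4 hydroxyl by ionic hydrogenation and delivers 13.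

Step 5. The C4 cation may lose the C3 proton to give the 3-benzyloxy-2H-chromene, or the acid may open the C2–O1 bond, instead of clean hydride capture at C4. The fallback sets out from 12 and comes back at 14. Compound 12 is hydrogenated directly (H2, Pd(OH)2/C, THF/AcOH): once the 5- and 7-benzyl ethers fall, the phenolic Mannich base expels amine 8 through a quinone methide that is hydrogenated at C4, while the remaining benzyl ethers are cleaved in the same operation. This is the known reductive deamination of phenolic Mannich bases and makes no new compound (F0).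

Step 6. The galloyl group may migrate from O3' to O4' once that phenol is free, and debenzylation may stall when the polyphenol adsorbs on the catalyst. The fallback sets out from 13 and comes back at 14. The benzyl ethers are cleaved without hydrogen by BCl3 with pentamethylbenzene as cation scavenger (CH2Cl2, −78 °C), an acidic, non-reducing medium in which acyl migration should not occur. It makes no new compound (F0).

Further compounds
F1 | step 4 | 2-(benzyloxy)-5-{(1R,2R)-2-(benzyloxy)-1-[3,5-bis(benzyloxy)phenoxy]-3-oxopropyl}phenyl 3,4,5-tris(benzyloxy)benzoate | O=C(Oc1cc([C@@H](Oc2cc(OCc3ccccc3)cc(OCc3ccccc3)c2)[C@@H](OCc2ccccc2)C=O)ccc1OCc1ccccc1)c1cc(OCc2ccccc2)c(OCc2ccccc2)c(OCc2ccccc2)c1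
F2 | step 4 | 2-(benzyloxy)-5-[(2R,3S)-3,5,7-tris(benzyloxy)-4-hydroxychroman-2-yl]phenyl 3,4,5-tris(benzyloxy)benzoate (both C4 epimers) | O=C(Oc1cc([C@H]2Oc3cc(OCc4ccccc4)cc(OCc4ccccc4)c3C(O)[C@@H]2OCc2ccccc2)ccc1OCc1ccccc1)c1cc(OCc2ccccc2)c(OCc2ccccc2)c(OCc2ccccc2)c1
F0 | step 5 | none | none
F0 | step 6 | none | none
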